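**Retrosynthetic overview**

1. Schizotenuin A is cut last at its two ester C–O bonds. This gives the benzofuran diacid 21 (O7 allyl, catechol acetonide) and two molecules of allyl-protected (R)-danshensu 23; both stereocentres are bought, not made.
2. Feature used: ring A (C3a–C4–C5–C6–C7–C7a) is joined to the furan only through C3a–C7a and carries oxygen at C7 and the acrylate at C5. A furan with a silyl enol ether on one carbon and an (E,E)-dienoate on the next already holds C6=C7, C7a=C3a and C4=C5 as a cis-locked hexatriene, so ring A needs only the C5–C6 bond.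
3. Ring A comes from six-electron electrocyclization of triene 16 followed by DDQ dehydrogenation to 18. Triene 16 comes from ketone 15 (silyl triflate), and 15 from aldehyde 12 and triethyl 4-phosphonocrotonate.
4. Furan 12 comes from dimethyl furan-3,4-dicarboxylate. The two esters are told apart first (monosaponification, borane reduction), then C2 is arylated (magnesiation, Negishi coupling) and C5 acetylated (second magnesiation, Weinreb amide).
5. Ring order: the furan and the three catechol rings are bought; ring A is the only ring formed (step 10). The phenols are freed at the end by acid (acetonide) and zerovalent palladium (seven allyl groups).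

Key step: step 10

Remark: (R)-danshensu is taken as its commercial sodium salt and its configuration is carried unchanged into both ester stereocentres; every other starting material is achiral.

**Route**

Step 1
Reactants: 1 dimethyl furan-3,4-dicarboxylate
Product: 2 4-(methoxycarbonyl)furan-3-carboxylic acid
Conditions: KOH (1.0 equiv), MeOH, 25 °C; then 1 M HCl
Reagents that add atoms: potassium hydroxide, [K+].[OH-]
Why: Monosaponification (ester hydrolysis) of a symmetric diester, in which the carboxylate formed first should deactivate the neighbouring ester towards hydroxide, so one equivalent of base should stop at the half ester and tell the two ring carbons apart.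

Step 2
Reactants: 2 4-(methoxycarbonyl)furan-3-carboxylic acid
Product: 3 methyl 4-(hydroxymethyl)furan-3-carboxylate
Conditions: BH3·SMe2, THF, 0 → 25 °C; then MeOH
Reagents that add atoms: none
Why: Chemoselective borane reduction, since borane reduces a free carboxylic acid through its acyloxyborane far faster than an ester, so only the acid should go to the primary alcohol.

Step 3
Reactants: 3 methyl 4-(hydroxymethyl)furan-3-carboxylate
Product: 4 methyl 4-{[tert-butyl(dimethyl)silyl]oxymethyl}furan-3-carboxylate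
Conditions: TBSCl, imidazole, DMF, 25 °C
Reagents that add atoms: tert-butyl(chloro)dimethylsilane, CC(C)(C)[Si](C)(C)Cl
Why: Standard silyl ether protection of a primary alcohol, so that the two metalations that follow meet no acidic OH.

Step 4
Reactants: 4 methyl 4-{[tert-butyl(dimethyl)silyl]oxymethyl}furan-3-carboxylate; 5 5-bromo-2,2-dimethyl-1,3-benzodioxole
Product: 8 methyl 4-{[tert-butyl(dimethyl)silyl]oxymethyl}-2-(2,2-dimethyl-1,3-benzodioxol-5-yl)furan-3-carboxylate, via furan-2-ylmagnesium chloride 6 (not isolated), via furan-2-ylzinc chloride 7 (not isolated)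
Conditions: TMPMgCl·LiCl, THF, −20 °C; ZnCl2, −20 → 25 °C; then 5, Pd(OAc)2 (2 mol%), SPhos (4 mol%), 50 °C
Reagents that add atoms: none
Why: Ester-directed deprotonative magnesiation should occur at C2, the CH flanked by the ring oxygen and the ester, and transmetalation to zinc followed by Negishi cross-coupling should place the protected catechol ring there.

Step 5
Reactants: 8 methyl 4-{[tert-butyl(dimethyl)silyl]oxymethyl}-2-(2,2-dimethyl-1,3-benzodioxol-5-yl)furan-3-carboxylate
Product: 10 methyl 5-acetyl-4-{[tert-butyl(dimethyl)silyl]oxymethyl}-2-(2,2-dimethyl-1,3-benzodioxol-5-yl)furan-3-carboxylate, via furan-5-ylmagnesium chloride 9 (not isolated)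
Conditions: TMPMgCl·LiCl, THF, 25 °C; then MeC(O)N(OMe)Me, 0 → 25 °C; aq NH4Cl
Reagents that add atoms: N-methoxy-N-methylacetamide, CC(=O)N(C)OC
Why: C5–H is the only ring hydrogen left and lies next to the ring oxygen, so a second deprotonative magnesiation followed by Weinreb ketone synthesis (the chelated tetrahedral adduct prevents double addition) should give the methyl ketone.

Step 6
Reactants: 10 methyl 5-acetyl-4-{[tert-butyl(dimethyl)silyl]oxymethyl}-2-(2,2-dimethyl-1,3-benzodioxol-5-yl)furan-3-carboxylate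
Product: 11 methyl 5-acetyl-2-(2,2-dimethyl-1,3-benzodioxol-5-yl)-4-(hydroxymethyl)furan-3-carboxylate
Conditions: Bu4NF, AcOH, THF, 0 → 25 °C
Reagents that add atoms: none
Why: Fluoride-induced desilylation, buffered with acetic acid so that no free alkoxide can add to the neighbouring ketone or ester, should free the primary alcohol.

Step 7
Reactants: 11 methyl 5-acetyl-2-(2,2-dimethyl-1,3-benzodioxol-5-yl)-4-(hydroxymethyl)furan-3-carboxylate
Product: 12 methyl 5-acetyl-2-(2,2-dimethyl-1,3-benzodioxol-5-yl)-4-formylfuran-3-carboxylate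
Conditions: Dess–Martin periodinane, CH2Cl2, 0 → 25 °C
Reagents that add atoms: none
Why: Dess–Martin oxidation of a primary furylmethanol should stop at the aldehyde and leave the ketone, the ester and the acetonide untouched.

Step 8
Reactants: 12 methyl 5-acetyl-2-(2,2-dimethyl-1,3-benzodioxol-5-yl)-4-formylfuran-3-carboxylate; 13 triethyl 4-phosphonocrotonate
Product: 15 methyl 5-acetyl-2-(2,2-dimethyl-1,3-benzodioxol-5-yl)-4-[(1E,3E)-4-ethoxycarbonylbuta-1,3-dienyl]furan-3-carboxylate, via lithiated phosphonate 14 (not isolated)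
Conditions: 13, LiN(SiMe3)2, THF, −78 °C; then 12, −78 → 0 °C
Reagents that add atoms: none
Why: Vinylogous Horner–Wadsworth–Emmons olefination, in which the preformed stabilised phosphonate anion (no excess base, so the methyl ketone is not enolised) should add to the aldehyde much faster than to the hindered ketone and give the new alkene with E geometry while the E alkene of the reagent is kept.

Step 9
Reactants: 15 methyl 5-acetyl-2-(2,2-dimethyl-1,3-benzodioxol-5-yl)-4-[(1E,3E)-4-ethoxycarbonylbuta-1,3-dienyl]furan-3-carboxylate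
Product: 16 methyl 5-{1-[tert-butyl(dimethyl)silyl]oxyethenyl}-2-(2,2-dimethyl-1,3-benzodioxol-5-yl)-4-[(1E,3E)-4-ethoxycarbonylbuta-1,3-dienyl]furan-3-carboxylate
Conditions: TBSOTf, Et3N, CH2Cl2, 0 °C
Reagents that add atoms: tert-butyldimethylsilyl trifluoromethanesulfonate, CC(C)(C)[Si](C)(C)OS(=O)(=O)C(F)(F)F
Why: Soft enolisation (silyl triflate and tertiary amine) of the methyl ketone, which can enolise only towards its CH3 group, should give the silyl enol ether, and neither ester has an α-hydrogen.

Step 10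
Reactants: 16 methyl 5-{1-[tert-butyl(dimethyl)silyl]oxyethenyl}-2-(2,2-dimethyl-1,3-benzodioxol-5-yl)-4-[(1E,3E)-4-ethoxycarbonylbuta-1,3-dienyl]furan-3-carboxylate
Product: 18 methyl 7-[tert-butyl(dimethyl)silyl]oxy-2-(2,2-dimethyl-1,3-benzodioxol-5-yl)-5-[(E)-3-ethoxy-3-oxoprop-1-enyl]-1-benzofuran-3-carboxylate, via 5,6-dihydrobenzofuran 17 (not isolated)
Conditions: o-xylene (degassed, dilute), 140 °C; then DDQ (1.2 equiv), 25 °C
Reagents that add atoms: none
Why: In 16 the enol ether C=C (future C6=C7), the furan C4=C5 bond (future C3a=C7a) and the proximal E alkene of the dienoate (future C4=C5) make up a 2-silyloxyhexatriene whose central double bond is held cis by the furan, so heating should bring about a thermal disrotatory six-electron electrocyclization that forms only the C5–C6 bond and closes the six-membered ring A as the 5,6-dihydro compound 17. The closest known reaction type is the thermal electrocyclization and dehydrogenation of 2,3-dialkenyl furans, thiophenes and indoles to benzo-fused heteroarenes, here with a donor (silyloxy) and a vinylogous acceptor (the unsaturated ester) on the triene, which should lower the barrier. DDQ is added only after the enol ether has been consumed, so that it cannot attack that group; it removes hydride from the doubly allylic C5–H and a proton is lost from C6, and the gain of benzofuran aromaticity makes this irreversible. The C5 stereocentre of 17 is transient and racemic and is erased on aromatisation, so no stereocontrol is needed. The selectivity needed is periselectivity: the E geometry of the proximal alkene excludes both the eight-electron closure of the whole tetraene and the other six-electron closure, which would need this alkene as its cis central bond, so the furan-centred triene is the only one able to close. The distal alkene takes no part and should emerge as the E-acrylate at C5, and the enol ether oxygen as the C7 silyl ether.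

Step 11
Reactants: 18 methyl 7-[tert-butyl(dimethyl)silyl]oxy-2-(2,2-dimethyl-1,3-benzodioxol-5-yl)-5-[(E)-3-ethoxy-3-oxoprop-1-enyl]-1-benzofuran-3-carboxylate
Product: 20 methyl 2-(2,2-dimethyl-1,3-benzodioxol-5-yl)-5-[(E)-3-ethoxy-3-oxoprop-1-enyl]-7-(prop-2-enyloxy)-1-benzofuran-3-carboxylate, via cesium phenoxide 19 (not isolated)
Conditions: CsF, allyl bromide, DMF, 25 °C
Reagents that add atoms: allyl bromide, C=CCBr
Why: Fluoride cleaves the aryl silyl ether and the phenoxide so formed is alkylated in the same flask (Williamson ether synthesis), which exchanges the base-labile silyl group at O7 for an allyl ether that survives saponification.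

Step 12
Reactants: 20 methyl 2-(2,2-dimethyl-1,3-benzodioxol-5-yl)-5-[(E)-3-ethoxy-3-oxoprop-1-enyl]-7-(prop-2-enyloxy)-1-benzofuran-3-carboxylate
Product: 21 5-[(E)-2-carboxyethenyl]-2-(2,2-dimethyl-1,3-benzodioxol-5-yl)-7-(prop-2-enyloxy)-1-benzofuran-3-carboxylic acid
Conditions: LiOH, THF/MeOH/H2O, 50 °C; then 1 M HCl, 0 °C
Reagents that add atoms: lithium hydroxide, [Li+].[OH-]
Why: Saponification of both the ethyl acrylate and the more hindered C3 methyl ester, to which the allyl ether and the acetonide are inert.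

Step 13
Reactants: 22 sodium (2R)-3-(3,4-dihydroxyphenyl)-2-hydroxypropanoate (danshensu sodium salt)
Product: 23 prop-2-enyl (2R)-3-[3,4-bis(prop-2-enyloxy)phenyl]-2-hydroxypropanoate
Conditions: allyl bromide (3.3 equiv), K2CO3, DMF, 25 °C
Reagents that add atoms: allyl bromide, C=CCBr
Why: O-Alkylation of the carboxylate and the two phenoxides (Williamson type), in which K2CO3 deprotonates neither the secondary alcohol nor the α-CH, so the alcohol stays free and the R stereocentre is untouched.

Step 14
Reactants: 21 5-[(E)-2-carboxyethenyl]-2-(2,2-dimethyl-1,3-benzodioxol-5-yl)-7-(prop-2-enyloxy)-1-benzofuran-3-carboxylic acid; 23 prop-2-enyl (2R)-3-[3,4-bis(prop-2-enyloxy)phenyl]-2-hydroxypropanoate (two molecules are taken up, one by each acid group of 21)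
Product: 25 fully protected Schizotenuin A (O7 allyl ether; acetonide on the C2 catechol; both (R)-danshensu units as allyl ester bis-allyl ethers), via bis(acyl chloride) 24 (not isolated)
Conditions: 1-chloro-N,N,2-trimethylprop-1-en-1-amine (2.2 equiv), CH2Cl2, 0 → 25 °C; then 23 (2.4 equiv), pyridine, DMAP (cat.), 0 → 25 °C
Reagents that add atoms: prop-2-enyl (2R)-3-[3,4-bis(prop-2-enyloxy)phenyl]-2-hydroxypropanoate (the second molecule of 23), O[C@H](Cc1ccc(OCC=C)c(OCC=C)c1)C(=O)OCC=C
Why: Neutral conversion of both acids into acyl chlorides with the α-chloroenamine, then DMAP-catalysed acylation of the secondary alcohol of one molecule of 23 at each acyl chloride (double esterification through the acyl chlorides), in which the C–O bond at the stereocentre is not broken, so both new ester centres keep the R configuration of danshensu.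

Step 15
Reactants: 25 fully protected Schizotenuin A
Product: 26 hepta-allyl Schizotenuin A (as 25 but with the free catechol on the C2 aryl ring)
Conditions: TFA/H2O (9:1), CH2Cl2, 0 → 25 °C
Reagents that add atoms: none
Why: Acid-catalysed hydrolysis of the catechol isopropylidene ketal, to which allyl ethers, allyl esters and the two ester links should be stable at room temperature.

Step 16
Reactants: 26 hepta-allyl Schizotenuin A
Product: 27 Schizotenuin A
Conditions: Pd(PPh3)4 (10 mol%), morpholine, THF (degassed), 25 °C; then 1 M HCl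
Reagents that add atoms: none
Why: Tsuji–Trost deallylation, in which zerovalent palladium ionises the five aryl allyl ethers and the two allyl esters to π-allyl complexes that morpholine captures, under conditions that should leave the two ester links, the E-acrylate and both R stereocentres untouched.

**Compound list**

1 | dimethyl furan-3,4-dicarboxylate | COC(=O)c1cocc1C(=O)OC | starting material
2 | 4-(methoxycarbonyl)furan-3-carboxylic acid | COC(=O)c1cocc1C(=O)O | intermediate
3 | methyl 4-(hydroxymethyl)furan-3-carboxylate | COC(=O)c1cocc1CO | intermediate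
4 | methyl 4-{[tert-butyl(dimethyl)silyl]oxymethyl}furan-3-carboxylate | COC(=O)c1cocc1CO[Si](C)(C)C(C)(C)C | intermediate
5 | 5-bromo-2,2-dimethyl-1,3-benzodioxole | CC1(C)Oc2ccc(Br)cc2O1 | starting material
6 | chloro[3-(methoxycarbonyl)-4-(silyloxymethyl)furan-2-yl]magnesium (LiCl complex) | COC(=O)c1c([Mg]Cl)occ1CO[Si](C)(C)C(C)(C)C | intermediate
7 | chloro[3-(methoxycarbonyl)-4-(silyloxymethyl)furan-2-yl]zinc | COC(=O)c1c([Zn]Cl)occ1CO[Si](C)(C)C(C)(C)C | intermediate
8 | methyl 4-{[tert-butyl(dimethyl)silyl]oxymethyl}-2-(2,2-dimethyl-1,3-benzodioxol-5-yl)furan-3-carboxylate | COC(=O)c1c(-c2ccc3OC(C)(C)Oc3c2)occ1CO[Si](C)(C)C(C)(C)C | intermediate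
9 | C5-magnesiated 8 (furan-5-ylmagnesium chloride, LiCl complex) | COC(=O)c1c(-c2ccc3OC(C)(C)Oc3c2)oc([Mg]Cl)c1CO[Si](C)(C)C(C)(C)C | intermediate
10 | methyl 5-acetyl-4-{[tert-butyl(dimethyl)silyl]oxymethyl}-2-(2,2-dimethyl-1,3-benzodioxol-5-yl)furan-3-carboxylate | COC(=O)c1c(-c2ccc3OC(C)(C)Oc3c2)oc(C(C)=O)c1CO[Si](C)(C)C(C)(C)C | intermediate
11 | methyl 5-acetyl-2-(2,2-dimethyl-1,3-benzodioxol-5-yl)-4-(hydroxymethyl)furan-3-carboxylate | COC(=O)c1c(-c2ccc3OC(C)(C)Oc3c2)oc(C(C)=O)c1CO | intermediate
12 | methyl 5-acetyl-2-(2,2-dimethyl-1,3-benzodioxol-5-yl)-4-formylfuran-3-carboxylate | COC(=O)c1c(-c2ccc3OC(C)(C)Oc3c2)oc(C(C)=O)c1C=O | intermediate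
13 | triethyl 4-phosphonocrotonate, ethyl (E)-4-(diethoxyphosphoryl)but-2-enoate | CCOC(=O)/C=C/CP(=O)(OCC)OCC | starting material
14 | lithium (E)-1-(diethoxyphosphoryl)-4-ethoxy-4-oxobut-2-en-1-ide | CCOC(=O)/C=C/[CH-]P(=O)(OCC)OCC.[Li+] | intermediate
15 | methyl 5-acetyl-2-(2,2-dimethyl-1,3-benzodioxol-5-yl)-4-[(1E,3E)-4-ethoxycarbonylbuta-1,3-dienyl]furan-3-carboxylate | CCOC(=O)/C=C/C=C/c1c(C(=O)OC)c(-c2ccc3OC(C)(C)Oc3c2)oc1C(C)=O | intermediate
16 | methyl 5-{1-[tert-butyl(dimethyl)silyl]oxyethenyl}-2-(2,2-dimethyl-1,3-benzodioxol-5-yl)-4-[(1E,3E)-4-ethoxycarbonylbuta-1,3-dienyl]furan-3-carboxylate | CCOC(=O)/C=C/C=C/c1c(C(=O)OC)c(-c2ccc3OC(C)(C)Oc3c2)oc1C(=C)O[Si](C)(C)C(C)(C)C | intermediate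
17 | methyl 7-[tert-butyl(dimethyl)silyl]oxy-2-(2,2-dimethyl-1,3-benzodioxol-5-yl)-5-[(E)-3-ethoxy-3-oxoprop-1-enyl]-5,6-dihydro-1-benzofuran-3-carboxylate (racemic at C5) | CCOC(=O)/C=C/C1CC(O[Si](C)(C)C(C)(C)C)=C2OC(-c3ccc4OC(C)(C)Oc4c3)=C(C(=O)OC)C2=C1 | intermediate
18 | methyl 7-[tert-butyl(dimethyl)silyl]oxy-2-(2,2-dimethyl-1,3-benzodioxol-5-yl)-5-[(E)-3-ethoxy-3-oxoprop-1-enyl]-1-benzofuran-3-carboxylate | CCOC(=O)/C=C/c1cc(O[Si](C)(C)C(C)(C)C)c2oc(-c3ccc4OC(C)(C)Oc4c3)c(C(=O)OC)c2c1 | intermediate
19 | cesium 2-(2,2-dimethyl-1,3-benzodioxol-5-yl)-5-[(E)-3-ethoxy-3-oxoprop-1-enyl]-3-(methoxycarbonyl)-1-benzofuran-7-olate | [Cs+].CCOC(=O)/C=C/c1cc([O-])c2oc(-c3ccc4OC(C)(C)Oc4c3)c(C(=O)OC)c2c1 | intermediate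
20 | methyl 2-(2,2-dimethyl-1,3-benzodioxol-5-yl)-5-[(E)-3-ethoxy-3-oxoprop-1-enyl]-7-(prop-2-enyloxy)-1-benzofuran-3-carboxylate | CCOC(=O)/C=C/c1cc(OCC=C)c2oc(-c3ccc4OC(C)(C)Oc4c3)c(C(=O)OC)c2c1 | intermediate
21 | 5-[(E)-2-carboxyethenyl]-2-(2,2-dimethyl-1,3-benzodioxol-5-yl)-7-(prop-2-enyloxy)-1-benzofuran-3-carboxylic acid | OC(=O)/C=C/c1cc(OCC=C)c2oc(-c3ccc4OC(C)(C)Oc4c3)c(C(=O)O)c2c1 | intermediate
22 | sodium (2R)-3-(3,4-dihydroxyphenyl)-2-hydroxypropanoate (danshensu sodium salt) | [Na+].O[C@H](Cc1ccc(O)c(O)c1)C([O-])=O | starting material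
23 | prop-2-enyl (2R)-3-[3,4-bis(prop-2-enyloxy)phenyl]-2-hydroxypropanoate | O[C@H](Cc1ccc(OCC=C)c(OCC=C)c1)C(=O)OCC=C | intermediate
24 | 5-[(E)-3-chloro-3-oxoprop-1-enyl]-2-(2,2-dimethyl-1,3-benzodioxol-5-yl)-7-(prop-2-enyloxy)-1-benzofuran-3-carbonyl chloride | ClC(=O)/C=C/c1cc(OCC=C)c2oc(-c3ccc4OC(C)(C)Oc4c3)c(C(Cl)=O)c2c1 | intermediate
25 | fully protected Schizotenuin A: O7 allyl ether, acetonide on the C2 catechol, both (R)-danshensu units as allyl ester bis-allyl ethers | O=C(/C=C/c1cc(OCC=C)c2oc(-c3ccc4OC(C)(C)Oc4c3)c(C(=O)O[C@H](Cc3ccc(OCC=C)c(OCC=C)c3)C(=O)OCC=C)c2c1)O[C@H](Cc1ccc(OCC=C)c(OCC=C)c1)C(=O)OCC=C | intermediate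
26 | hepta-allyl Schizotenuin A: as 25 with the free catechol on the C2 aryl ring | O=C(/C=C/c1cc(OCC=C)c2oc(-c3ccc(O)c(O)c3)c(C(=O)O[C@H](Cc3ccc(OCC=C)c(OCC=C)c3)C(=O)OCC=C)c2c1)O[C@H](Cc1ccc(OCC=C)c(OCC=C)c1)C(=O)OCC=C | intermediate
27 | Schizotenuin A | O=C(/C=C/c1cc(O)c2oc(-c3ccc(O)c(O)c3)c(C(=O)O[C@H](Cc3ccc(O)c(O)c3)C(=O)O)c2c1)O[C@H](Cc1ccc(O)c(O)c1)C(=O)O | target

**Step count**

Total: 16 steps. Longest linear sequence: 15 steps (steps 1–12 and 14–16, from dimethyl furan-3,4-dicarboxylate); step 13 is a one-step side branch.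

**Steps most likely to fail**

Step 10 (ring closure and aromatisation). The closure costs the furan its aromaticity and may be slow at temperatures the enol silane tolerates. Enol ether that is still present when the quinone is added may be attacked by it. The dihydro intermediate may also shift hydrogen and lose silanol before it is dehydrogenated. The fallback keeps the same electrocyclization but builds the oxidation level into the triene, so that aromatisation is an elimination and no oxidant is needed. It sets out from 16. NBS in THF at −78 °C should convert the silyl enol ether into methyl 5-(bromoacetyl)-2-(2,2-dimethyl-1,3-benzodioxol-5-yl)-4-[(1E,3E)-4-ethoxycarbonylbuta-1,3-dienyl]furan-3-carboxylate F1. TBSOTf and iPr2NEt in CH2Cl2 should then give the (Z)-2-bromo-1-silyloxyethenyl furan F2, in which bromine sits on the outer side of the triene terminus. Heating F2 in o-xylene with 2,6-lutidine should close ring A to the 6-bromo-5,6-dihydrobenzofuran F3, which should lose HBr at once through its acidic C5–H (electrocyclization followed by dehydrohalogenation, a known way to arenes). The route is rejoined at 18.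

Step 5 (C5 acetylation). C5–H has no directing group beside it, so deprotonation may be incomplete, and at the longer times then needed the amide base or the furylmagnesium species may attack the ester. The fallback replaces deprotonation by electrophilic substitution and cross-coupling. It sets out from 8. NBS in DMF at 0 °C should brominate the only free furan position, an α carbon that is more reactive than the benzodioxole ring, giving methyl 5-bromo-4-{[tert-butyl(dimethyl)silyl]oxymethyl}-2-(2,2-dimethyl-1,3-benzodioxol-5-yl)furan-3-carboxylate F4. Stille coupling with tributyl(1-ethoxyvinyl)stannane (Pd(PPh3)4, toluene, 100 °C) should give the 5-(1-ethoxyethenyl)furan F5. Brief treatment with oxalic acid in wet THF should hydrolyse the enol ether to the methyl ketone, and the route is rejoined at 10.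

Step 16 (global deallylation). Seven allyl groups must leave in one operation; some aryl allyl ethers may remain, and the freed catechols may be oxidised by air in the basic amine medium. The fallback moves the danshensu units to acid-labile 4-methoxybenzyl groups, so that palladium has only one allyl ether to remove. It sets out from 22 and from 21. Alkylation of 22 with 4-methoxybenzyl chloride and K2CO3 in DMF should give (4-methoxyphenyl)methyl (2R)-3-{3,4-bis[(4-methoxyphenyl)methoxy]phenyl}-2-hydroxypropanoate F6. Coupling of two molecules of F6 with 21 through the bis(acyl chloride) 24, as in step 14, should give the bis-ester F7. Pd(PPh3)4 and morpholine should remove the single allyl ether at O7 to give the 7-hydroxy bis-ester F8. TFA/CH2Cl2/H2O with pentamethylbenzene as cation scavenger should then cleave the four benzyl ethers, the two benzyl esters and the acetonide together, and the route is rejoined at 27.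

**Further compounds**

F1 | step 10 | methyl 5-(bromoacetyl)-2-(2,2-dimethyl-1,3-benzodioxol-5-yl)-4-[(1E,3E)-4-ethoxycarbonylbuta-1,3-dienyl]furan-3-carboxylate | CCOC(=O)/C=C/C=C/c1c(C(=O)OC)c(-c2ccc3OC(C)(C)Oc3c2)oc1C(=O)CBr
F2 | step 10 | methyl 5-{(Z)-2-bromo-1-[tert-butyl(dimethyl)silyl]oxyethenyl}-2-(2,2-dimethyl-1,3-benzodioxol-5-yl)-4-[(1E,3E)-4-ethoxycarbonylbuta-1,3-dienyl]furan-3-carboxylate | CCOC(=O)/C=C/C=C/c1c(C(=O)OC)c(-c2ccc3OC(C)(C)Oc3c2)oc1/C(O[Si](C)(C)C(C)(C)C)=C/Br
F3 | step 10 | methyl 6-bromo-7-[tert-butyl(dimethyl)silyl]oxy-2-(2,2-dimethyl-1,3-benzodioxol-5-yl)-5-[(E)-3-ethoxy-3-oxoprop-1-enyl]-5,6-dihydro-1-benzofuran-3-carboxylate | CCOC(=O)/C=C/C1C(Br)C(O[Si](C)(C)C(C)(C)C)=C2OC(-c3ccc4OC(C)(C)Oc4c3)=C(C(=O)OC)C2=C1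
F4 | step 5 | methyl 5-bromo-4-{[tert-butyl(dimethyl)silyl]oxymethyl}-2-(2,2-dimethyl-1,3-benzodioxol-5-yl)furan-3-carboxylate | COC(=O)c1c(-c2ccc3OC(C)(C)Oc3c2)oc(Br)c1CO[Si](C)(C)C(C)(C)C
F5 | step 5 | methyl 4-{[tert-butyl(dimethyl)silyl]oxymethyl}-2-(2,2-dimethyl-1,3-benzodioxol-5-yl)-5-(1-ethoxyethenyl)furan-3-carboxylate | COC(=O)c1c(-c2ccc3OC(C)(C)Oc3c2)oc(C(=C)OCC)c1CO[Si](C)(C)C(C)(C)C
F6 | step 16 | (4-methoxyphenyl)methyl (2R)-3-{3,4-bis[(4-methoxyphenyl)methoxy]phenyl}-2-hydroxypropanoate | O[C@H](Cc1ccc(OCc2ccc(OC)cc2)c(OCc2ccc(OC)cc2)c1)C(=O)OCc1ccc(OC)cc1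
F7 | step 16 | bis-ester of 21 with two units of F6 (O7 allyl ether, C2-catechol acetonide, both R) | O=C(/C=C/c1cc(OCC=C)c2oc(-c3ccc4OC(C)(C)Oc4c3)c(C(=O)O[C@H](Cc3ccc(OCc4ccc(OC)cc4)c(OCc4ccc(OC)cc4)c3)C(=O)OCc3ccc(OC)cc3)c2c1)O[C@H](Cc1ccc(OCc2ccc(OC)cc2)c(OCc2ccc(OC)cc2)c1)C(=O)OCc1ccc(OC)cc1
F8 | step 16 | 7-hydroxy analogue of F7 | O=C(/C=C/c1cc(O)c2oc(-c3ccc4OC(C)(C)Oc4c3)c(C(=O)O[C@H](Cc3ccc(OCc4ccc(OC)cc4)c(OCc4ccc(OC)cc4)c3)C(=O)OCc3ccc(OC)cc3)c2c1)O[C@H](Cc1ccc(OCc2ccc(OC)cc2)c(OCc2ccc(OC)cc2)c1)C(=O)OCc1ccc(OC)cc1
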